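**Plan**
- Retrosynthesis: the pivalate on the C2 aryl oxygen is removed first, then both aryl–carbonyl bonds are cut. The enabling feature is that the ketone carbon on C3 of the dihydrobenzofuran and the ketone carbon ending the three-carbon chain on C5 carry the same 2,4-dihydroxyphenyl ring, which is resorcinol bonded through its C4. Both therefore come from one diacid and two molecules of resorcinol.
- The diacid is traced to a dibenzyl ester. The dihydrofuran ring is then cut at C3–C3a and C2–O1 into two molecules of benzyl 4-hydroxycinnamate.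
- Forward: esterification, oxidative dimerisation (closes the dihydrofuran ring, the only ring made), resolution, pivaloylation, hydrogenation with hydrogenolysis to the diacid, two-fold acylation of resorcinol, depivaloylation.
- Stereochemistry: the 2,3-trans relationship comes from the ring closure in the dimerisation, and the absolute configuration from chromatography on a chiral phase. No later step creates a stereocentre, and trans is the thermodynamic arrangement.

Key step: step 6

Remark on the chemistry: with a carbonyl group on C3 the descriptors (2S,3S) denote the 2,3-trans arrangement and stay the same for compounds 6 to 13; the enantiomer collected in step 3 is to be assigned as (2S,3S) by electronic circular dichroism against a computed spectrum before it is carried on.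

**Route**

Step 1
Reactants: 1 (E)-4-hydroxycinnamic acid; 2 benzyl bromide
Product: 3 benzyl (E)-4-hydroxycinnamate
Conditions: KHCO3 (1.2 equiv), DMF, 40 °C
Reagents that add atoms: benzyl bromide (compound 2), BrCc1ccccc1
Why: Carboxylate O-alkylation (SN2 esterification): KHCO3 ionises only the carboxylic acid and leaves the less acidic phenol protonated, so benzyl bromide should react at the carboxylate alone.

Step 2
Reactants: 3 benzyl (E)-4-hydroxycinnamate (two molecules)
Product: 5 racemic trans dibenzyl ester of the 2-(4-hydroxyphenyl)-2,3-dihydrobenzofuran dimer, via quinone methide 4 (not isolated)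
Conditions: Ag2O (0.55 equiv), MeCN, rt, dark, N2
Reagents that add atoms: none
Why: Oxidative phenol coupling (biomimetic 8–5' radical dimerisation): Ag2O generates phenoxyl radicals that join the acrylate α-carbon of one unit to the carbon ortho to the hydroxyl of the other, and after rearomatisation the phenol oxygen adds to quinone methide 4 in a 5-exo-trig closure that sets both new stereocentres, C2 and C3, in the less strained trans relationship, as a racemate.

Step 3
Reactants: 5 racemic trans dibenzyl ester
Product: 6 benzyl (2S,3S)-5-[(E)-3-(benzyloxy)-3-oxoprop-1-enyl]-2-(4-hydroxyphenyl)-2,3-dihydro-1-benzofuran-3-carboxylate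
Conditions: preparative HPLC, amylose tris(3,5-dimethylphenylcarbamate) on silica, hexane/i-PrOH, rt
Reagents that add atoms: none
Why: Chromatographic resolution of enantiomers on a polysaccharide chiral stationary phase, a standard method for 2-aryl-2,3-dihydrobenzofuran-3-carboxylates; no bond is changed and the absolute configuration of the route is fixed by collecting the (2S,3S) antipode.

Step 4
Reactants: 6 (2S,3S) phenol dibenzyl ester; 7 pivaloyl chloride
Product: 8 benzyl (2S,3S)-5-[(E)-3-(benzyloxy)-3-oxoprop-1-enyl]-2-[4-(pivaloyloxy)phenyl]-2,3-dihydro-1-benzofuran-3-carboxylate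
Conditions: pyridine (3 equiv), DMAP (cat.), CH2Cl2, 0 °C to rt
Reagents that add atoms: pivaloyl chloride (compound 7), CC(C)(C)C(Cl)=O
Why: Acylation of a phenol with an acyl chloride under nucleophilic catalysis; the weak amine base does not enolise the C3 ester, and the bulky ester is chosen to resist acyl transfer in step 6.

Step 5
Reactants: 8 pivalate dibenzyl ester
Product: 9 (2S,3S)-5-(2-carboxyethyl)-2-[4-(pivaloyloxy)phenyl]-2,3-dihydro-1-benzofuran-3-carboxylic acid
Conditions: H2 (1 atm), 10% Pd/C, EtOAc, rt, stopped after uptake of 3 equiv H2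
Reagents that add atoms: none
Why: Heterogeneous catalytic hydrogenation saturates the acrylate C=C and hydrogenolyses both benzyl esters, two fast processes, under neutral conditions that cannot enolise C3, whereas the ring C2–O1 bond, a benzylic ether on an aryl ring deactivated by the pivaloyloxy group, should be cleaved much more slowly.

Step 6
Reactants: 9 diacid pivalate; 10 resorcinol (2.5–3 equiv)
Product: 12 4-[(2S,3S)-3-(2,4-dihydroxybenzoyl)-5-[3-(2,4-dihydroxyphenyl)-3-oxopropyl]-2,3-dihydro-1-benzofuran-2-yl]phenyl pivalate, via bis(difluoroboron) chelate 11 (not isolated)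
Conditions: BF3·OEt2 (neat, excess), 85 °C, Ar; then 10% aq. NaOAc, rt
Reagents that add atoms: resorcinol (compound 10), Oc1cccc(O)c1
Why: BF3 converts each carboxyl group of 9 into an acyloxyborane-type electrophile that acylates resorcinol at C4 (para to one hydroxyl, ortho to the other), either directly or by O-acylation followed by a Fries shift, and each new ortho-hydroxy ketone is held as the difluoroboron chelate 11, which deactivates that ring toward a second acylation and is hydrolysed by aqueous NaOAc. The closest known reaction type is the BF3·OEt2-mediated Friedel–Crafts (Nencki-type) acylation of resorcinol by arylacetic, 2-arylpropanoic and 3-arylpropanoic acids that gives deoxybenzoins and dihydrochalcones, here run at both carboxyl groups of one diacid. No ring is closed and no stereocentre is created; the C2 and C3 centres should persist because trans is the thermodynamic arrangement, so enolisation at C3 returns the same diastereomer, while ionisation of C2–O1, the only other path to stereochemical loss, is disfavoured by the electron-poor 4-pivaloyloxyphenyl group. The step needs C4 over C2 selectivity on resorcinol, secured by the crowding of C2 between two hydroxyls and by chelation of the product, and intermolecular acylation over indanone closure of the propanoic chain, secured by the far higher nucleophilicity of resorcinol compared with C4 and C6 of ring A, which lie meta to O1. The hindered pivalate should survive, and any of it that is lost gives 13 directly, so the material converges in step 7.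

Step 7
Reactants: 12 bis-ketone pivalate
Product: 13 1-(2,4-dihydroxyphenyl)-3-[(2S,3S)-3-(2,4-dihydroxybenzoyl)-2-(4-hydroxyphenyl)-2,3-dihydro-1-benzofuran-5-yl]propan-1-one (target)
Conditions: K2CO3 (6 equiv), degassed MeOH, 0 °C to rt, Ar; then 1 M HCl to pH 4
Reagents that add atoms: none
Why: Base-mediated transesterification (methanolysis) of the aryl pivalate; under these conditions the 4-hydroxyl of each 2,4-dihydroxyphenyl ketone is ionised, which turns both carbonyls into vinylogous carboxylates and so should prevent deprotonation at C3 and β-elimination of O1, leaving both stereocentres untouched.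

**Compound list**
1 | (E)-4-hydroxycinnamic acid (p-coumaric acid) | OC(=O)/C=C/c1ccc(O)cc1 | starting material
2 | benzyl bromide | BrCc1ccccc1 | starting material
3 | benzyl (E)-3-(4-hydroxyphenyl)prop-2-enoate | O=C(OCc1ccccc1)/C=C/c1ccc(O)cc1 | intermediate
4 | quinone methide, benzyl (E)-3-{3-[1-(benzyloxycarbonyl)-2-(4-oxocyclohexa-2,5-dien-1-ylidene)ethyl]-4-hydroxyphenyl}prop-2-enoate (racemic) | O=C1C=CC(=CC(C(=O)OCc2ccccc2)c2cc(/C=C/C(=O)OCc3ccccc3)ccc2O)C=C1 | intermediate (not isolated)
5 | racemic trans benzyl 5-[(E)-3-(benzyloxy)-3-oxoprop-1-enyl]-2-(4-hydroxyphenyl)-2,3-dihydro-1-benzofuran-3-carboxylate (1:1 mixture of the (2S,3S) and (2R,3R) forms) | O=C(OCc1ccccc1)/C=C/c1ccc2c(c1)[C@H](C(=O)OCc1ccccc1)[C@@H](c1ccc(O)cc1)O2.O=C(OCc1ccccc1)/C=C/c1ccc2c(c1)[C@@H](C(=O)OCc1ccccc1)[C@H](c1ccc(O)cc1)O2 | intermediate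
6 | benzyl (2S,3S)-5-[(E)-3-(benzyloxy)-3-oxoprop-1-enyl]-2-(4-hydroxyphenyl)-2,3-dihydro-1-benzofuran-3-carboxylate | O=C(OCc1ccccc1)/C=C/c1ccc2c(c1)[C@H](C(=O)OCc1ccccc1)[C@@H](c1ccc(O)cc1)O2 | intermediate
7 | pivaloyl chloride | CC(C)(C)C(Cl)=O | starting material
8 | benzyl (2S,3S)-5-[(E)-3-(benzyloxy)-3-oxoprop-1-enyl]-2-[4-(pivaloyloxy)phenyl]-2,3-dihydro-1-benzofuran-3-carboxylate | O=C(OCc1ccccc1)/C=C/c1ccc2c(c1)[C@H](C(=O)OCc1ccccc1)[C@@H](c1ccc(OC(=O)C(C)(C)C)cc1)O2 | intermediate
9 | (2S,3S)-5-(2-carboxyethyl)-2-[4-(pivaloyloxy)phenyl]-2,3-dihydro-1-benzofuran-3-carboxylic acid | OC(=O)CCc1ccc2c(c1)[C@H](C(=O)O)[C@@H](c1ccc(OC(=O)C(C)(C)C)cc1)O2 | intermediate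
10 | resorcinol | Oc1cccc(O)c1 | starting material
11 | bis(difluoroboron) chelate of 12 (each 2-hydroxyaryl ketone bound as a six-membered O–BF2–O=C chelate) | Oc1ccc2c(c1)O[B-](F)(F)[O+]=C2CCc1ccc2c(c1)[C@H](C1=[O+][B-](F)(F)Oc3cc(O)ccc31)[C@@H](c1ccc(OC(=O)C(C)(C)C)cc1)O2 | intermediate (not isolated)
12 | 4-[(2S,3S)-3-(2,4-dihydroxybenzoyl)-5-[3-(2,4-dihydroxyphenyl)-3-oxopropyl]-2,3-dihydro-1-benzofuran-2-yl]phenyl 2,2-dimethylpropanoate | O=C(CCc1ccc2c(c1)[C@H](C(=O)c1ccc(O)cc1O)[C@@H](c1ccc(OC(=O)C(C)(C)C)cc1)O2)c1ccc(O)cc1O | intermediate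
13 | 1-(2,4-dihydroxyphenyl)-3-[(2S,3S)-3-(2,4-dihydroxybenzoyl)-2-(4-hydroxyphenyl)-2,3-dihydro-1-benzofuran-5-yl]propan-1-one | O=C(CCc1ccc2c(c1)[C@H](C(=O)c1ccc(O)cc1O)[C@@H](c1ccc(O)cc1)O2)c1ccc(O)cc1O | target

**Totals**
Total step count: 7. Longest linear sequence: 7 steps (1 to 13).

**Steps most likely to fail**

1. Step 6. The hindered C3 carboxyl may acylate too slowly, so that reaction stops after the chain ketone. The activated C3 acyl group may also lose CO and aromatise the dihydrofuran ring, or the Lewis acid may open the C2–O1 bond at 85 °C. The fallback sets out from diacid 9 and forms the same two aryl–carbonyl bonds by cross-coupling instead of electrophilic substitution. Thiophenol with EDC·HCl and catalytic DMAP in CH2Cl2 at 0 °C should give the bis(S-phenyl thioester) F1. Liebeskind–Srogl coupling of F1 with 2,4-bis(benzyloxy)phenylboronic acid (Pd2(dba)3, tri(2-furyl)phosphine, copper thiophene-2-carboxylate Cu(O2CC4H3S), THF, 50 °C) is a neutral ketone synthesis that tolerates α-stereocentres and should give the tetrabenzyl ether F2. Hydrogenolysis of the four benzyl ethers (H2, Pd/C, EtOAc) comes back to the route at 12.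

2. Step 7. Deprotonation at C3 followed by β-elimination of O1 and reclosure would erode the enantiomeric purity, and the polyphenolate may oxidise in air. The fallback sets out from 6 and avoids the protecting group, and with it any basic step. Hydrogenation of 6 (H2, Pd/C, EtOAc) saturates the acrylate and removes both benzyl esters to give the free-phenol diacid F3. Acylation of resorcinol 10 by F3 in BF3·OEt2 under the conditions of step 6 then arrives directly at 13.

3. Step 5. Over-reduction by hydrogenolysis of the benzylic C2–O1 bond would open the dihydrofuran ring before both benzyl esters are gone. The fallback sets out from 8 and uses no metal-catalysed hydrogenation. Diimide generated from 2-nitrobenzenesulfonyl hydrazide and Et3N in CH2Cl2 at rt saturates the acrylate without touching C–O bonds and should give the saturated dibenzyl ester F4. BCl3 with pentamethylbenzene as cation scavenger (CH2Cl2, −78 °C) then cleaves both benzyl esters and comes back to the route at 9.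

**Further compounds**
F1 | step 6 | S-phenyl (2S,3S)-5-[3-oxo-3-(phenylsulfanyl)propyl]-2-[4-(pivaloyloxy)phenyl]-2,3-dihydro-1-benzofuran-3-carbothioate | O=C(CCc1ccc2c(c1)[C@H](C(=O)Sc1ccccc1)[C@@H](c1ccc(OC(=O)C(C)(C)C)cc1)O2)Sc1ccccc1
F2 | step 6 | 4-[(2S,3S)-3-[2,4-bis(benzyloxy)benzoyl]-5-{3-[2,4-bis(benzyloxy)phenyl]-3-oxopropyl}-2,3-dihydro-1-benzofuran-2-yl]phenyl 2,2-dimethylpropanoate | O=C(CCc1ccc2c(c1)[C@H](C(=O)c1ccc(OCc3ccccc3)cc1OCc1ccccc1)[C@@H](c1ccc(OC(=O)C(C)(C)C)cc1)O2)c1ccc(OCc2ccccc2)cc1OCc1ccccc1
F3 | step 7 | (2S,3S)-5-(2-carboxyethyl)-2-(4-hydroxyphenyl)-2,3-dihydro-1-benzofuran-3-carboxylic acid | OC(=O)CCc1ccc2c(c1)[C@H](C(=O)O)[C@@H](c1ccc(O)cc1)O2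
F4 | step 5 | benzyl (2S,3S)-5-[3-(benzyloxy)-3-oxopropyl]-2-[4-(pivaloyloxy)phenyl]-2,3-dihydro-1-benzofuran-3-carboxylate | O=C(OCc1ccccc1)CCc1ccc2c(c1)[C@H](C(=O)OCc1ccccc1)[C@@H](c1ccc(OC(=O)C(C)(C)C)cc1)O2
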